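**Strategy.** Everything rests on cutting the C2–C3 bond of the dihydropyran ring of the chroman. The carbinol carbon C3 and the O1-bearing quaternary C2 (the vicinal C–O pattern of that ring) are both acceptor carbons, so they are joined by reductive polarity reversal. The precursor is an arylacetaldehyde whose ortho oxygen carries an (E)-1-methyl-2-[(R)-p-tolylsulfinyl]vinyl group. SmI2 turns the aldehyde into a ketyl that closes the ring 6-exo onto the O-substituted alkene carbon, creating the C3 alcohol with the sulfoxide directing its configuration. Raney Ni then converts the sulfinylmethyl arm into the second C2 methyl and frees the phenols, and a methylene bridge to the pyrone completes the target.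

Key step: step 8

Assumption: base-equilibrated phenoxide addition (step 6) is taken to give the (E)-vinyl sulfoxide, and the ketyl (step 8) to be delivered on the alkene face carrying the sulfinyl oxygen; if geometry or sense of induction proves opposite, the enantiomeric menthyl (R)-p-toluenesulfinate is used in step 5.

Step 1
Reactants: 1 phloroglucinol; 2 (S)-2-methylbutanoyl chloride
Product: 3 (2S)-2-methyl-1-(2,4,6-trihydroxyphenyl)butan-1-one
Conditions: AlCl3 (4 equiv), CH2Cl2/PhNO2, 0 °C to rt; aq. HCl work-up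
Reagents that add atoms: none
Why: Friedel–Crafts C-acylation of the symmetric triol should give a single regioisomer, and the acidic, base-free medium should leave the α-stereocentre of the acyl group untouched.

Step 2
Reactants: 3
Product: 4 (2S)-1-[2,4-bis(benzyloxy)-6-hydroxyphenyl]-2-methylbutan-1-one
Conditions: BnBr (2.1 equiv), K2CO3 (2.2 equiv), acetone, 50 °C
Reagents that add atoms: benzyl bromide, BrCc1ccccc1
Why: Williamson etherification should stop after the para and one ortho hydroxyl, because the remaining ortho hydroxyl is chelated to the ketone and the two ortho positions are equivalent.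

Step 3
Reactants: 4
Product: 5 (2S)-1-[2-(allyloxy)-4,6-bis(benzyloxy)phenyl]-2-methylbutan-1-one
Conditions: allyl bromide (1.5 equiv), K2CO3 (2 equiv), DMF, 50 °C
Reagents that add atoms: allyl bromide, C=CCBr
Why: Williamson O-allylation of the chelated phenol should proceed in the dipolar solvent with the reactive allylic halide.

Step 4
Reactants: 5
Product: 6 (2S)-1-[3-allyl-4,6-bis(benzyloxy)-2-hydroxyphenyl]-2-methylbutan-1-one
Conditions: 1,2-dichlorobenzene, 180 °C, sealed tube
Reagents that add atoms: none
Why: the aromatic Claisen rearrangement can deliver the allyl group only to the single free ortho carbon, and tautomerization restores the chelated phenol that later becomes O1.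

Step 5
Reactants: 7 (1R,2S,5R)-menthyl (S)-p-toluenesulfinate; 8 1-propynylmagnesium bromide
Product: 9 (S)-1-propynyl p-tolyl sulfoxide
Conditions: THF/toluene, −20 to 0 °C; then aq. NH4Cl
Reagents that add atoms: none
Why: the Andersen sulfoxide synthesis displaces menthoxide at sulfur with clean inversion, which fixes the sulfur configuration of the auxiliary.

Step 6
Reactants: 6; 9
Product: 10 (2S)-1-[3-allyl-4,6-bis(benzyloxy)-2-({(E)-1-[(R)-p-tolylsulfinyl]prop-1-en-2-yl}oxy)phenyl]-2-methylbutan-1-one
Conditions: Cs2CO3 (0.3 equiv), MeCN, 40 °C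
Reagents that add atoms: none
Why: oxa-Michael addition of the phenoxide to the linear alkynyl sulfoxide tolerates the hindered phenol, should settle at the (E)-isomer (aryloxy trans to sulfur) under reversible base catalysis, and does not touch sulfur.

Step 7
Reactants: 10
Product: 12 {4,6-bis(benzyloxy)-3-[(2S)-2-methylbutanoyl]-2-({(E)-1-[(R)-p-tolylsulfinyl]prop-1-en-2-yl}oxy)phenyl}acetaldehyde, via ozonide 11 (not isolated)
Conditions: O3, CH2Cl2, −78 °C, Sudan Red 7B end-point indicator; then PPh3 (1.2 equiv), −78 °C to rt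
Reagents that add atoms: ozone, [O-][O+]=O
Why: ozonolysis should take the monosubstituted allyl alkene well before the sulfinyl-deactivated trisubstituted alkene, the dye marking the end point, and phosphine reduction of the ozonide frees the aldehyde.

Step 8
Reactants: 12
Product: 13 (2S)-1-[(2S,3S)-5,7-bis(benzyloxy)-3-hydroxy-2-methyl-2-{[(R)-p-tolylsulfinyl]methyl}chroman-8-yl]-2-methylbutan-1-one
Conditions: SmI2 (3 equiv, 0.1 M in THF), MeOH (4 equiv), THF, −78 to 0 °C
Reagents that add atoms: none
Why: SmI2 reduces the aldehyde to a samarium ketyl that adds to the oxygen-bearing β-carbon of the vinyl sulfoxide, and a second electron transfer followed by protonation by MeOH leaves the CH2S(O)Tol arm, so two acceptor carbons are joined by reductive polarity reversal. The closest known reaction type is the SmI2-induced reductive cyclization of aldehydes onto β-alkoxyacrylates and β-alkoxyvinyl sulfoxides that gives 3-hydroxytetrahydropyrans. The dihydropyran ring (O1, C2, C3, C4, C4a, C8a) closes in the 6-exo-trig mode through a half-chair in which samarium bridges the ketyl oxygen and the sulfinyl oxygen. At C2 the methyl cis to sulfur forces the sulfur lone pair into the alkene plane (A1,3 strain), so S–O and p-tolyl lie on opposite faces and the ketyl arrives on the S–O face, anti to p-tolyl, which for the (E),(R)-sulfinyl acceptor should give (2S). At C3 the O–Sm bond sits pseudo-equatorial and trans to the sulfinylmethyl arm in that chelate, which translates the face selection at C2 into (3S). The step needs aldehyde-over-ketone chemoselectivity, secured because the C8 ketone is α-branched, flanked by two ortho oxygens and twisted out of conjugation, and it needs attack at the O-substituted carbon, secured by the polarization of the sulfinyl acceptor.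

Step 9
Reactants: 13
Product: 14 (2S)-1-[(3S)-3,5,7-trihydroxy-2,2-dimethylchroman-8-yl]-2-methylbutan-1-one
Conditions: Raney Ni (W-2, excess), H2 (1 atm), EtOH, rt to 40 °C
Reagents that add atoms: none
Why: Raney nickel desulfurization should cleave both C–S bonds so that the sulfinylmethyl arm becomes the second C2 methyl (C2 is then no longer a stereocentre), and the same hydrogenolysis should remove both O-benzyl groups without touching C3.

Step 10
Reactants: 15 pentan-3-one
Product: 16 (Z)-3-(trimethylsilyloxy)pent-2-ene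
Conditions: Me3SiCl (1.2 equiv), Et3N (2.4 equiv), DMF, 80 °C
Reagents that add atoms: chlorotrimethylsilane, C[Si](C)(C)Cl
Why: thermodynamic O-silylation of the symmetric ketone should give the silyl enol ether, whose double-bond geometry is of no consequence for the next step.

Step 11
Reactants: 16; 17 malonyl dichloride
Product: 18 6-ethyl-4-hydroxy-5-methyl-2H-pyran-2-one
Conditions: Et2O, −20 °C to rt
Reagents that add atoms: none
Why: in the Effenberger pyrone synthesis the enol ether is C-acylated by one acid chloride and the resulting enol oxygen closes onto the second one, which should give the 4-hydroxy-2-pyrone directly.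

Step 12
Reactants: 18; 14
Product: 20 6-ethyl-4-hydroxy-5-methyl-3-({(3S)-3,5,7-trihydroxy-2,2-dimethyl-8-[(2S)-2-methylbutanoyl]chroman-6-yl}methyl)-2H-pyran-2-one, via Mannich base 19 (not isolated)
Conditions: N,N-dimethylmethyleneiminium iodide (1.05 equiv), CH2Cl2, rt, 1 h; then 14 (1.0 equiv), MeCN, 60 °C
Reagents that add atoms: Eschenmoser's salt (N,N-dimethylmethyleneiminium iodide), C=[N+](C)C.[I-]
Why: Mannich aminomethylation at C3 of the pyrone followed by thermal loss of dimethylamine should give the 3-methylene-pyrandione, which is captured in a Michael-type Friedel–Crafts alkylation by C6, the only free aromatic carbon of 14.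

**Compound list**

1 | phloroglucinol | Oc1cc(O)cc(O)c1 | starting material
2 | (S)-2-methylbutanoyl chloride | CC[C@H](C)C(=O)Cl | starting material
3 | (2S)-2-methyl-1-(2,4,6-trihydroxyphenyl)butan-1-one | CC[C@H](C)C(=O)c1c(O)cc(O)cc1O | intermediate
4 | (2S)-1-[2,4-bis(benzyloxy)-6-hydroxyphenyl]-2-methylbutan-1-one | CC[C@H](C)C(=O)c1c(O)cc(OCc2ccccc2)cc1OCc1ccccc1 | intermediate
5 | (2S)-1-[2-(allyloxy)-4,6-bis(benzyloxy)phenyl]-2-methylbutan-1-one | CC[C@H](C)C(=O)c1c(OCC=C)cc(OCc2ccccc2)cc1OCc1ccccc1 | intermediate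
6 | (2S)-1-[3-allyl-4,6-bis(benzyloxy)-2-hydroxyphenyl]-2-methylbutan-1-one | CC[C@H](C)C(=O)c1c(O)c(CC=C)c(OCc2ccccc2)cc1OCc1ccccc1 | intermediate
7 | (1R,2S,5R)-menthyl (S)-p-toluenesulfinate | Cc1ccc(cc1)[S@@](=O)O[C@@H]1C[C@H](C)CC[C@H]1C(C)C | starting material
8 | 1-propynylmagnesium bromide | CC#C[Mg]Br | starting material
9 | (S)-1-propynyl p-tolyl sulfoxide | CC#C[S@@](=O)c1ccc(C)cc1 | intermediate
10 | (2S)-1-[3-allyl-4,6-bis(benzyloxy)-2-({(E)-1-[(R)-p-tolylsulfinyl]prop-1-en-2-yl}oxy)phenyl]-2-methylbutan-1-one | CC[C@H](C)C(=O)c1c(O/C(C)=C/[S@@](=O)c2ccc(C)cc2)c(CC=C)c(OCc2ccccc2)cc1OCc1ccccc1 | intermediate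
11 | 1,2,4-trioxolane (ozonide) of 10 at the allyl group, mixture at the ring carbon | CC[C@H](C)C(=O)c1c(O/C(C)=C/[S@@](=O)c2ccc(C)cc2)c(CC2OCOO2)c(OCc2ccccc2)cc1OCc1ccccc1 | intermediate
12 | {4,6-bis(benzyloxy)-3-[(2S)-2-methylbutanoyl]-2-({(E)-1-[(R)-p-tolylsulfinyl]prop-1-en-2-yl}oxy)phenyl}acetaldehyde | CC[C@H](C)C(=O)c1c(O/C(C)=C/[S@@](=O)c2ccc(C)cc2)c(CC=O)c(OCc2ccccc2)cc1OCc1ccccc1 | intermediate
13 | (2S)-1-[(2S,3S)-5,7-bis(benzyloxy)-3-hydroxy-2-methyl-2-{[(R)-p-tolylsulfinyl]methyl}chroman-8-yl]-2-methylbutan-1-one | CC[C@H](C)C(=O)c1c(OCc2ccccc2)cc(OCc2ccccc2)c2c1O[C@](C)(C[S@@](=O)c1ccc(C)cc1)[C@@H](O)C2 | intermediate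
14 | (2S)-1-[(3S)-3,5,7-trihydroxy-2,2-dimethylchroman-8-yl]-2-methylbutan-1-one | CC[C@H](C)C(=O)c1c(O)cc(O)c2c1OC(C)(C)[C@@H](O)C2 | intermediate
15 | pentan-3-one | CCC(=O)CC | starting material
16 | (Z)-3-(trimethylsilyloxy)pent-2-ene | C/C=C(/CC)O[Si](C)(C)C | intermediate
17 | malonyl dichloride | O=C(Cl)CC(=O)Cl | starting material
18 | 6-ethyl-4-hydroxy-5-methyl-2H-pyran-2-one | CCc1oc(=O)cc(O)c1C | intermediate
19 | 3-[(dimethylamino)methyl]-6-ethyl-4-hydroxy-5-methyl-2H-pyran-2-one | CCc1oc(=O)c(CN(C)C)c(O)c1C | intermediate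
20 | 6-ethyl-4-hydroxy-5-methyl-3-({(3S)-3,5,7-trihydroxy-2,2-dimethyl-8-[(2S)-2-methylbutanoyl]chroman-6-yl}methyl)-2H-pyran-2-one | CCc1oc(=O)c(Cc2c(O)c3c(c(C(=O)[C@@H](C)CC)c2O)OC(C)(C)[C@@H](O)C3)c(O)c1C | target

**Count.** Total steps: 12. Longest linear sequence: 9 steps (1, 2, 3, 4, 6, 7, 8, 9, 12).

**Steps most likely to fail**

Step 8. The facial discrimination in the ketyl addition may be poor or reversed, so that C3 epimers form. The fallback sets out from 12 and comes back at 13. The SmI2 ring closure is run as in step 8 without regard to the isomer ratio. The carbinol mixture is oxidized with Dess–Martin periodinane (CH2Cl2, NaHCO3, rt) to (2S)-1-[5,7-bis(benzyloxy)-2-methyl-3-oxo-2-{[(R)-p-tolylsulfinyl]methyl}chroman-8-yl]-2-methylbutan-1-one F1, either configuration at C2. This ketone, flanked by a fully substituted carbon and a methylene, is reduced under reagent control with (R)-2-methyl-CBS-oxazaborolidine and catecholborane (toluene, −40 °C), which should give the (3S)-alcohol whatever the configuration at C2. The product is 13 together with its C2 epimer, (2S)-1-[(2R,3S)-5,7-bis(benzyloxy)-3-hydroxy-2-methyl-2-{[(R)-p-tolylsulfinyl]methyl}chroman-8-yl]-2-methylbutan-1-one F2, which merges with 13 at 14 in step 9 because C2 becomes achiral there.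

Step 9. The hindered C8 aryl ketone may be over-reduced, or the benzyl ethers may cleave sluggishly on the sulfur-laden nickel surface. The fallback sets out from 13 and comes back at 14, separating the two tasks. Nickel boride (NiCl2·6H2O, NaBH4, MeOH/THF, 0 °C) should cleave only the C–S bonds and give (2S)-1-[(3S)-5,7-bis(benzyloxy)-3-hydroxy-2,2-dimethylchroman-8-yl]-2-methylbutan-1-one F3. The benzyl groups are then removed without any reductant by BCl3 and pentamethylbenzene (CH2Cl2, −78 °C) to give 14.

Step 7. Ozone may over-oxidize the sulfinyl-substituted enol-ether double bond or the sulfur. The fallback sets out from 6 and comes back at 12, so that ozone never meets the sulfoxide. Phenol 6 is ozonized (CH2Cl2/MeOH, −78 °C) and worked up with NaBH4 (−78 to 0 °C, the chelated hindered ketone surviving) to give (2S)-1-[4,6-bis(benzyloxy)-2-hydroxy-3-(2-hydroxyethyl)phenyl]-2-methylbutan-1-one F4. Its phenoxide, not the primary alcohol, adds to 9 under the conditions of step 6 to give (2S)-1-[4,6-bis(benzyloxy)-3-(2-hydroxyethyl)-2-({(E)-1-[(R)-p-tolylsulfinyl]prop-1-en-2-yl}oxy)phenyl]-2-methylbutan-1-one F5. Dess–Martin oxidation (CH2Cl2, rt) then gives aldehyde 12.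

**Further compounds**

F1 | step 8 | (2S)-1-[5,7-bis(benzyloxy)-2-methyl-3-oxo-2-{[(R)-p-tolylsulfinyl]methyl}chroman-8-yl]-2-methylbutan-1-one (either C2 configuration) | CC[C@H](C)C(=O)c1c(OCc2ccccc2)cc(OCc2ccccc2)c2c1OC(C)(C[S@@](=O)c1ccc(C)cc1)C(=O)C2
F2 | step 8 | (2S)-1-[(2R,3S)-5,7-bis(benzyloxy)-3-hydroxy-2-methyl-2-{[(R)-p-tolylsulfinyl]methyl}chroman-8-yl]-2-methylbutan-1-one | CC[C@H](C)C(=O)c1c(OCc2ccccc2)cc(OCc2ccccc2)c2c1O[C@@](C)(C[S@@](=O)c1ccc(C)cc1)[C@@H](O)C2
F3 | step 9 | (2S)-1-[(3S)-5,7-bis(benzyloxy)-3-hydroxy-2,2-dimethylchroman-8-yl]-2-methylbutan-1-one | CC[C@H](C)C(=O)c1c(OCc2ccccc2)cc(OCc2ccccc2)c2c1OC(C)(C)[C@@H](O)C2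
F4 | step 7 | (2S)-1-[4,6-bis(benzyloxy)-2-hydroxy-3-(2-hydroxyethyl)phenyl]-2-methylbutan-1-one | CC[C@H](C)C(=O)c1c(O)c(CCO)c(OCc2ccccc2)cc1OCc1ccccc1
F5 | step 7 | (2S)-1-[4,6-bis(benzyloxy)-3-(2-hydroxyethyl)-2-({(E)-1-[(R)-p-tolylsulfinyl]prop-1-en-2-yl}oxy)phenyl]-2-methylbutan-1-one | CC[C@H](C)C(=O)c1c(O/C(C)=C/[S@@](=O)c2ccc(C)cc2)c(CCO)c(OCc2ccccc2)cc1OCc1ccccc1
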